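Readings and results stem from a simulated flask with constants of no real substance.

- I turned the question round. For flask beta, with its substrate fed, to tie with flask zeta, the product curve of an all-in flask would have to lie flat over the last part of the run.

| setting | north-east | north | south-west | eta | beta | zeta |
|---|---|---|---|---|---|---|
| substrate | 0.10 M | 0.10 M | 0.10 M | 0.10 M | 0.10 M (fed, over 80 min) | 0.10 M |
| partner | 1.5 equiv | 1.5 equiv | 1.5 equiv | 1.50 equiv (fed, over 80 min) | 1.50 equiv | 1.50 equiv |
| catalyst | 18 mol% | 12 mol% | 27 mol% | 18 mol% | 18 mol% | 18 mol% |
| remark | run made earlier | run made earlier | run made earlier | all else is in the flask from the start; the feed brings no volume worth counting | all else is in the flask from the start; the feed brings no volume worth counting | everything together at the start |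
| time |  |  |  | 2.0 h | 2.0 h | 2.0 h |

north-east run (percent of the substrate charged)

| time / min | product / % | substrate / % |
|---|---|---|
| 15.0 | 0 | 90 |
| 40.0 | 3 | 72 |
| 80.0 | 9 | 53 |
| 120 | 18 | 37 |

north run (percent of the substrate charged)

| time / h | product / % | substrate / % |
|---|---|---|
| 0.667 | 2 | 80 |
| 1.33 | 5 | 63 |
| 2.00 | 8 | 50 |
| 2.50 | 13 | 43 |

south-west run (percent of the substrate charged)

| time / h | product / % | substrate / % |
|---|---|---|
| 0.333 | 2 | 79 |
| 0.833 | 10 | 53 |
| 1.50 | 25 | 32 |
| 2.50 | 41 | 15 |

(standard deviation of a reading: 1.5 percentage points)



- the flask with the highest amount of product, in percent of the substrate charged ("all alike" if they lie within 1.5 percentage points) (eta / beta / zeta / all alike)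
- final product, as a percentage of the substrate charged, in eta
- final product, as a percentage of the substrate charged, in beta
- final product, as a percentage of the substrate charged, in zeta

- Zeta repeats the charges of the north-east run, so I read it directly: 18 % product at 120 min.
- Substrate and product in that last reading sum to 55.0 %, so I took an unseen intermediate to stand between them, which makes two steps.
- Substrate is the limiting reagent, with partner at 1.5 equiv. If each product takes one partner, that reading uses 12.0 % of the charged c(partner), so I took c(partner) and c(catalyst) as constant and treated both steps as pseudo-first-order, and each portion of substrate then ages on its own.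
- A steady feed spreads those ages evenly, in beta from 40.0 min to 2.0 h. My rule was therefore the window mean, the all-in product curve averaged over the ages present in the fed flask; the readings at 40.0 min, 80.0 min and 120 min give 9.75 %.
- The curve is not flat: by this reckoning beta stands 8.2 percentage points below zeta, more than the margin of 1.5 points. The rule does not reach eta, where partner is fed, and the north-east, north and south-west runs each had 1.5 equiv of partner.
- The forecast gave zeta as best, with 18 % for zeta, 15 % for eta and 9 % for beta, below my window mean; of eta it wrote “little intermediate exists early, when partner is short”.
- Zeta gave 17.9 %, eta 15.6 % and beta 9.98 %, so zeta led and the forecast stood within its tolerance.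

    substrate + catalyst → catalyst + intermediate (k = 0.467 /M/min)
    partner + catalyst + intermediate → catalyst + product (k = 1.96 /M²/min)

- The window mean of 9.75 % stood beside the 9.98 % found in beta. For a beta fed over 0.133 h, the window is short enough to take its midpoint on the line between the last two readings, which gives 17.1 % against 17.1 % found. In beta after 2.00 h, the half-life of substrate by its step was 1.4 h, shorter than the 2.3 h of intermediate by its step. Beta then held 38.0 % intermediate against 9.98 % product.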